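A direct plan would join two finished arenes at the depside carbonyl. 2,6-Dimethoxy-4-methylbenzaldehyde A1 would be iodinated to A2, A2 would be coupled with methyl atrarate 1 under CO and Pd(OAc)2 to the depside dimethyl ether A3, BCl3 would cleave both methyl ethers to atranorin A4, and both rings would be chlorinated last. Its weakest steps would be:
- the carbonylative esterification: an iodide flanked by OMe and CH3, a crowded aroyl–palladium intermediate and a weakly nucleophilic phenol, under CO pressure beside a free aldehyde;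
- the double ether cleavage: protecting groups removed by a strong Lewis acid next to a cleavable aryl ester, length without complexity;
- the iodination, which adds an atom only to lose it again.

The route rests on building ring B after the depside ester, not on joining two arenes. In ring B, C1 (ester carbon) and C6 (CH3) are the two alkyne carbons of a but-2-ynoate, and C2(OH)–C3–C4(OH)–C5 is the carbon chain of acetoacetate. The ring A phenol is therefore acylated with unhindered but-2-ynoic acid, and the aryl ynoate takes up a 1,3-bis(silyloxy)diene in a Diels–Alder reaction; loss of methanol aromatises the adduct. One operation forms C1–C2 and C5–C6 and sets the 1,2,4,6 pattern. No carbonylation, no iodide handle and no methyl ether protection remain; the ring B chlorine and the formyl group are added afterwards, the formyl group at the last free position.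

Key step: step 5

Remark: the target has no stereocentre. Compounds 6 and 7 are used as the double-bond isomer mixtures in which they form and are drawn without geometry, since both alkenes end in the aromatic ring. Compounds 9 and 13 are transient racemates and are drawn without configuration.

Step 1
Reactants: 1 methyl atrarate (methyl 2,4-dihydroxy-3,6-dimethylbenzoate)
Product: 2 methyl 5-chloro-2,4-dihydroxy-3,6-dimethylbenzoate
Conditions: SO2Cl2 (1.05 equiv), CH2Cl2/Et2O, 0 °C → rt, dark
Reagents that add atoms: sulfuryl chloride, O=S(=O)(Cl)Cl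
Why: Electrophilic aromatic chlorination; C5 is the only ring C–H of 1 and lies ortho to the 4-OH and para to the 2-OH, and ionic conditions in the dark should leave the benzylic methyl groups untouched.

Step 2
Reactants: 2 methyl 5-chloro-2,4-dihydroxy-3,6-dimethylbenzoate; 3 but-2-ynoic acid (1.3 equiv)
Product: 4 2-chloro-5-hydroxy-4-(methoxycarbonyl)-3,6-dimethylphenyl but-2-ynoate
Conditions: N,N'-diisopropylcarbodiimide (1.3 equiv), DMAP (5 mol%), CH2Cl2, −10 → 0 °C
Reagents that add atoms: none
Why: Steglich esterification; the 2-OH is held in a hydrogen bond to the ester carbonyl, so the more acidic 4-OH should be acylated, the small linear butynoyl group meets little hindrance from the flanking CH3 and Cl, and low temperature with little DMAP should hold back isomerisation to the allenoate.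

Step 3
Reactants: 5 methyl acetoacetate
Product: 6 methyl 3-(trimethylsilyloxy)but-2-enoate
Conditions: Me3SiCl (1.2 equiv), Et3N (1.3 equiv), hexane, rt; filtration, distillation
Reagents that add atoms: chlorotrimethylsilane, C[Si](C)(C)Cl
Why: O-silylation of the enol of a β-keto ester (silyl enol ether formation), the standard first stage towards a bis-silyl dienol ether.

Step 4
Reactants: 6 methyl 3-(trimethylsilyloxy)but-2-enoate
Product: 7 1-methoxy-1,3-bis(trimethylsilyloxy)buta-1,3-diene
Conditions: LiN(iPr)2 (1.1 equiv), THF, −78 °C; Me3SiCl (1.2 equiv), −78 → 0 °C; hexane, filtration, used directly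
Reagents that add atoms: chlorotrimethylsilane, C[Si](C)(C)Cl
Why: γ-Deprotonation of the silyl enol ether to the extended ester enolate and O-silylation (silyl ketene acetal formation) should give the 1,3-dioxygenated diene.

Step 5
Reactants: 4 2-chloro-5-hydroxy-4-(methoxycarbonyl)-3,6-dimethylphenyl but-2-ynoate; 7 1-methoxy-1,3-bis(trimethylsilyloxy)buta-1,3-diene (3 equiv in two portions)
Product: 11 2-chloro-5-hydroxy-4-(methoxycarbonyl)-3,6-dimethylphenyl 2,4-dihydroxy-6-methylbenzoate, via trimethylsilyl ether 8 (not isolated), via cyclohexa-1,4-diene cycloadduct 9 (not isolated), via tris(trimethylsilyl) ether 10 (not isolated)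
Conditions: N,O-bis(trimethylsilyl)acetamide (1.5 equiv), toluene, 60 °C; then 7, 120 °C, sealed tube; then 1 M HCl, THF, rt
Reagents that add atoms: none
Why: Diels–Alder reaction of a 1,3-dioxygenated diene with a 2-alkynoate followed by aromatisation through loss of methanol is a known way from alkyl 2-alkynoates to 2,4-dihydroxy-6-alkylbenzoates and is applied here to the alkynoate of a phenol. The silylating agent first masks the acidic 2-OH of ring A as 8, so that it cannot protonate the ketene acetal. Ring B is closed as a six-membered carbocycle in a concerted, asynchronous [4+2] mode that forms C5–C6 and C1–C2; the largest HOMO coefficient lies on the CH2 terminus of 7 and the largest LUMO coefficient on the methyl-bearing β-carbon of the ynoate, so the CH2 carbon becomes C5 beside the methyl group and the ketene acetal carbon becomes C2 beside the ester, which gives the 2,4-dihydroxy-6-methyl pattern and not the 3,5-dioxygenated isomer. Adduct 9 should ionise at its mixed methyl silyl ketal to an arenium-type cation stabilised by both oxygen atoms and lose the C5 proton, methanol overall, to give 10; dilute acid then removes the three silyl groups and sends any surviving ketal through its hemiketal to the same phenol. No stereocentre remains, because the sp3 carbons of 9 become aromatic. The step needs chemoselectivity for the alkyne over the two ester carbonyls, which neutral conditions without a Lewis acid should secure, and the crowded depside ester is already in place because it was made from an unhindered alkynoic acid.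

Step 6
Reactants: 11 2-chloro-5-hydroxy-4-(methoxycarbonyl)-3,6-dimethylphenyl 2,4-dihydroxy-6-methylbenzoate
Product: 12 2-chloro-5-hydroxy-4-(methoxycarbonyl)-3,6-dimethylphenyl 3-chloro-4,6-dihydroxy-2-methylbenzoate (ring B: 5-Cl, 2,4-(OH)2, 6-CH3 in the numbering of the target)
Conditions: SO2Cl2 (1.0 equiv), Et2O, 0 °C, dark
Reagents that add atoms: sulfuryl chloride, O=S(=O)(Cl)Cl
Why: Electrophilic aromatic chlorination with one equivalent; ring A has no C–H left, and on ring B C5 (para to the chelated 2-OH, ortho to the free 4-OH) should react before C3 between the two hydroxyl groups, as is usual for 6-alkyl-2,4-dihydroxybenzoyl compounds.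

Step 7
Reactants: 12 2-chloro-5-hydroxy-4-(methoxycarbonyl)-3,6-dimethylphenyl 3-chloro-4,6-dihydroxy-2-methylbenzoate
Product: 14 2-chloro-5-hydroxy-4-(methoxycarbonyl)-3,6-dimethylphenyl 5-chloro-3-formyl-2,4-dihydroxy-6-methylbenzoate (target), via chloro(methoxy)methyl arene 13 (not isolated)
Conditions: Cl2CHOMe (2 equiv), TiCl4 (4 equiv), CH2Cl2, −10 → 0 °C; then 1 M HCl
Reagents that add atoms: dichloromethyl methyl ether, COC(Cl)Cl; water, O
Why: Rieche formylation; C3 of ring B is the only aromatic C–H left in the molecule and lies ortho to both phenols, the titanium phenoxide should deliver the chloro(methoxy)carbenium ion there, and aqueous acid hydrolyses 13 to the aldehyde while both esters should survive at or below 0 °C.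

**Compound list**
1 | methyl atrarate (methyl 2,4-dihydroxy-3,6-dimethylbenzoate) | COC(=O)c1c(C)cc(O)c(C)c1O | starting material
2 | methyl 5-chloro-2,4-dihydroxy-3,6-dimethylbenzoate | COC(=O)c1c(C)c(Cl)c(O)c(C)c1O | intermediate
3 | but-2-ynoic acid | CC#CC(=O)O | starting material
4 | 2-chloro-5-hydroxy-4-(methoxycarbonyl)-3,6-dimethylphenyl but-2-ynoate | CC#CC(=O)Oc1c(C)c(O)c(C(=O)OC)c(C)c1Cl | intermediate
5 | methyl acetoacetate | COC(=O)CC(C)=O | starting material
6 | methyl 3-(trimethylsilyloxy)but-2-enoate | COC(=O)C=C(C)O[Si](C)(C)C | intermediate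
7 | 1-methoxy-1,3-bis(trimethylsilyloxy)buta-1,3-diene | COC(O[Si](C)(C)C)=CC(=C)O[Si](C)(C)C | intermediate
8 | 2-chloro-4-(methoxycarbonyl)-3,6-dimethyl-5-(trimethylsilyloxy)phenyl but-2-ynoate | CC#CC(=O)Oc1c(C)c(O[Si](C)(C)C)c(C(=O)OC)c(C)c1Cl | intermediate
9 | 2-chloro-4-(methoxycarbonyl)-3,6-dimethyl-5-(trimethylsilyloxy)phenyl 6-methoxy-2-methyl-4,6-bis(trimethylsilyloxy)cyclohexa-1,4-diene-1-carboxylate (racemic) | COC(=O)c1c(C)c(Cl)c(OC(=O)C2=C(C)CC(O[Si](C)(C)C)=CC2(OC)O[Si](C)(C)C)c(C)c1O[Si](C)(C)C | intermediate
10 | 2-chloro-4-(methoxycarbonyl)-3,6-dimethyl-5-(trimethylsilyloxy)phenyl 2-methyl-4,6-bis(trimethylsilyloxy)benzoate | COC(=O)c1c(C)c(Cl)c(OC(=O)c2c(C)cc(O[Si](C)(C)C)cc2O[Si](C)(C)C)c(C)c1O[Si](C)(C)C | intermediate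
11 | 2-chloro-5-hydroxy-4-(methoxycarbonyl)-3,6-dimethylphenyl 2,4-dihydroxy-6-methylbenzoate | COC(=O)c1c(C)c(Cl)c(OC(=O)c2c(C)cc(O)cc2O)c(C)c1O | intermediate
12 | 2-chloro-5-hydroxy-4-(methoxycarbonyl)-3,6-dimethylphenyl 3-chloro-4,6-dihydroxy-2-methylbenzoate | COC(=O)c1c(C)c(Cl)c(OC(=O)c2c(C)c(Cl)c(O)cc2O)c(C)c1O | intermediate
13 | 2-chloro-5-hydroxy-4-(methoxycarbonyl)-3,6-dimethylphenyl 3-chloro-5-[chloro(methoxy)methyl]-4,6-dihydroxy-2-methylbenzoate (racemic; drawn with free phenols, titanium-bound in the flask) | COC(=O)c1c(C)c(Cl)c(OC(=O)c2c(C)c(Cl)c(O)c(C(Cl)OC)c2O)c(C)c1O | intermediate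
14 | 2-chloro-5-hydroxy-4-(methoxycarbonyl)-3,6-dimethylphenyl 5-chloro-3-formyl-2,4-dihydroxy-6-methylbenzoate | COC(=O)c1c(C)c(Cl)c(OC(=O)c2c(C)c(Cl)c(O)c(C=O)c2O)c(C)c1O | target

Total step count: 7. Longest linear sequence: 5 steps (steps 1, 2, 5, 6, 7; the diene branch through steps 3 and 4 is equally long).

Steps most likely to fail

Step 5. Thermal decay of diene 7 (silyl shift, adventitious hydrolysis) may outrun cycloaddition to the trisubstituted ynoate, and the adduct may lose silanol instead of methanol and so keep a methyl ether at C2 of ring B. The fallback sets out from 2 and closes ring B from an open chain. 2,2,6-Trimethyl-4H-1,3-dioxin-4-one would be acetylated at its 6-methyl group (LiN(SiMe3)2, THF, −78 °C; acetyl chloride) to 2,2-dimethyl-6-(2-oxopropyl)-4H-1,3-dioxin-4-one F1. The dianion of F1 (LiN(iPr)2, 2.2 equiv) would be acetylated with N-methoxy-N-methylacetamide to 6-(2,4-dioxopentyl)-2,2-dimethyl-4H-1,3-dioxin-4-one F2. Heating F2 with 2 in toluene at 110 °C would release acetone and an acylketene, which the 4-OH of 2 should trap as 2-chloro-5-hydroxy-4-(methoxycarbonyl)-3,6-dimethylphenyl 3,5,7-trioxooctanoate F3. Aldol closure of C2 onto the C7 ketone and dehydration (Et3N, CH2Cl2; then silica gel or HCl in dioxane) would return to the route at 11.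

Step 6. Chlorination may spread to C3 of ring B or run on to the 3,5-dichloride. The fallback sets out from 4 and lets the cycloaddition place the chlorine. Methyl 4-chloroacetoacetate would be silylated (Me3SiCl, Et3N) to methyl 4-chloro-3-(trimethylsilyloxy)but-2-enoate F4 and then (LiN(iPr)2, Me3SiCl, −78 °C) to 4-chloro-1-methoxy-1,3-bis(trimethylsilyloxy)buta-1,3-diene F5. Cycloaddition of F5 to silyl ether 8, made from 4 as in step 5, would give 2-chloro-4-(methoxycarbonyl)-3,6-dimethyl-5-(trimethylsilyloxy)phenyl 3-chloro-6-methoxy-2-methyl-4,6-bis(trimethylsilyloxy)cyclohexa-1,4-diene-1-carboxylate F6. The chlorine-bearing diene terminus bonds to the methyl-bearing alkyne carbon, so loss of methanol would leave the chlorine at C5 in 2-chloro-4-(methoxycarbonyl)-3,6-dimethyl-5-(trimethylsilyloxy)phenyl 3-chloro-2-methyl-4,6-bis(trimethylsilyloxy)benzoate F7. Dilute HCl would return to the route at 12.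

Step 7. Attack at the doubly flanked, deactivated C3 may be slow, and TiCl4 may cleave or transfer the depside acyl group. The fallback sets out from 12 and brings in the carbon as an amine, without a Lewis acid or an oxocarbenium electrophile. Aminomethylation with hexamethylenetetramine in CF3CO2H at 80 °C and hydride shift in the same flask (Duff reaction) would give 2-chloro-5-hydroxy-4-(methoxycarbonyl)-3,6-dimethylphenyl 3-chloro-4,6-dihydroxy-2-methyl-5-[(methylimino)methyl]benzoate F8. Aqueous HCl would hydrolyse F8 and return to the route at 14.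

Further compounds
F1 | step 5 | 2,2-dimethyl-6-(2-oxopropyl)-4H-1,3-dioxin-4-one | CC(=O)CC1=CC(=O)OC(C)(C)O1
F2 | step 5 | 6-(2,4-dioxopentyl)-2,2-dimethyl-4H-1,3-dioxin-4-one | CC(=O)CC(=O)CC1=CC(=O)OC(C)(C)O1
F3 | step 5 | 2-chloro-5-hydroxy-4-(methoxycarbonyl)-3,6-dimethylphenyl 3,5,7-trioxooctanoate | CC(=O)CC(=O)CC(=O)CC(=O)Oc1c(C)c(O)c(C(=O)OC)c(C)c1Cl
F4 | step 6 | methyl 4-chloro-3-(trimethylsilyloxy)but-2-enoate | COC(=O)C=C(CCl)O[Si](C)(C)C
F5 | step 6 | 4-chloro-1-methoxy-1,3-bis(trimethylsilyloxy)buta-1,3-diene | COC(O[Si](C)(C)C)=CC(=CCl)O[Si](C)(C)C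
F6 | step 6 | 2-chloro-4-(methoxycarbonyl)-3,6-dimethyl-5-(trimethylsilyloxy)phenyl 3-chloro-6-methoxy-2-methyl-4,6-bis(trimethylsilyloxy)cyclohexa-1,4-diene-1-carboxylate (mixture of racemic diastereomers) | COC(=O)c1c(C)c(Cl)c(OC(=O)C2=C(C)C(Cl)C(O[Si](C)(C)C)=CC2(OC)O[Si](C)(C)C)c(C)c1O[Si](C)(C)C
F7 | step 6 | 2-chloro-4-(methoxycarbonyl)-3,6-dimethyl-5-(trimethylsilyloxy)phenyl 3-chloro-2-methyl-4,6-bis(trimethylsilyloxy)benzoate | COC(=O)c1c(C)c(Cl)c(OC(=O)c2c(C)c(Cl)c(O[Si](C)(C)C)cc2O[Si](C)(C)C)c(C)c1O[Si](C)(C)C
F8 | step 7 | 2-chloro-5-hydroxy-4-(methoxycarbonyl)-3,6-dimethylphenyl 3-chloro-4,6-dihydroxy-2-methyl-5-[(methylimino)methyl]benzoate | COC(=O)c1c(C)c(Cl)c(OC(=O)c2c(C)c(Cl)c(O)c(C=NC)c2O)c(C)c1O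
A1 | direct plan | 2,6-dimethoxy-4-methylbenzaldehyde | COc1cc(C)cc(OC)c1C=O
A2 | direct plan | 3-iodo-2,6-dimethoxy-4-methylbenzaldehyde | COc1cc(C)c(I)c(OC)c1C=O
A3 | direct plan | 3-hydroxy-4-(methoxycarbonyl)-2,5-dimethylphenyl 3-formyl-2,4-dimethoxy-6-methylbenzoate | COC(=O)c1c(C)cc(OC(=O)c2c(C)cc(OC)c(C=O)c2OC)c(C)c1O
A4 | direct plan | atranorin, 3-hydroxy-4-(methoxycarbonyl)-2,5-dimethylphenyl 3-formyl-2,4-dihydroxy-6-methylbenzoate | COC(=O)c1c(C)cc(OC(=O)c2c(C)cc(O)c(C=O)c2O)c(C)c1O
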